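**Strategy.** The oxepine ring B is disconnected at C2–C3 and C4–C5: C3, C4 and the carbinol carbon on C3 are the three carbons of methyl propiolate, inserted between the two enol-ether carbons of a cis-fused 2,3-dihydrofuran. One operation, an EtAlCl2-promoted (2+2) cycloaddition followed by opening of the donor–acceptor cyclobutene, forms both bonds, expands the five-membered ring to ring B and leaves a β-alkoxy acrylate ready for carbon addition at C2. The precursor is the bromo hexahydrobenzofuran enol ether in which C5a, C7 and C9a of the target are already set, made from α-angelica lactone and isopropyl vinyl ketone by two Michael additions, reduction, Appel inversion and lactone-to-enol-ether conversion.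

Key step: step 7

Remark on numbering and configuration: the target is cis-fused, with 5a-H, 9a-CH3, the bromine on C7 and the CH2Br on C2 all on the same face (2R,5aR,7S,9aS). The bicyclic enol ether is numbered as a 1-benzofuran, which makes it the 5-bromo-4,4,7a-trimethyl compound (gem-dimethyl on C4 next to C3a, bromine on C5, methyl on C7a).

Assumption: of the two pseudoenantiomeric cinchona squaramides (quinine- or quinidine-derived), the one that delivers (S)-3 is used; its sense of induction has to be established on this acceptor.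

**Step 1**
Reactants: 1 α-angelica lactone; 2 4-methylpent-1-en-3-one
Product: 3 (5S)-5-methyl-5-(4-methyl-3-oxopentyl)furan-2(5H)-one
Conditions: cinchona-derived tertiary amine–squaramide (10 mol%), toluene, −20 °C
Reagents that add atoms: none
Why: Organocatalytic enantioselective direct vinylogous Michael addition: the quinuclidine nitrogen deprotonates 1 to the 2-oxidofuran dienolate, which stays ion-paired in the chiral pocket while the squaramide hydrogen-bonds the enone, so the γ-carbon should add to the vinyl terminus through one face and set the quaternary centre (future C9a) as S.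

**Step 2**
Reactants: 3 (5S)-5-methyl-5-(4-methyl-3-oxopentyl)furan-2(5H)-one
Product: 4 (3aR,7aS)-4,4,7a-trimethylhexahydro-1-benzofuran-2,5-dione
Conditions: t-BuOK (0.3 equiv), t-BuOH/THF, 0 °C → rt
Reagents that add atoms: none
Why: Intramolecular Michael addition, 6-(enolendo)-exo-trig: only the isopropyl-side enolate can reach the butenolide β-carbon (the other would close a four-membered ring), and because the tether hangs from C7a the new C3a–C4 bond must form on its own face, which gives the cis fusion (3aR) by substrate control; catalytic base at low temperature is chosen so that ring closure outruns retro-Michael loss of the furanolate, which would erode enantiomeric purity.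

**Step 3**
Reactants: 4 (3aR,7aS)-4,4,7a-trimethylhexahydro-1-benzofuran-2,5-dione
Product: 5 (3aR,5R,7aS)-5-hydroxy-4,4,7a-trimethylhexahydro-1-benzofuran-2(3H)-one
Conditions: NaBH4, MeOH, −40 → −20 °C; aq. NH4Cl
Reagents that add atoms: none
Why: Diastereoselective ketone reduction: the small hydride should attack C5 axially from the convex face (the face of 3a-H and 7a-CH3, the other being shielded by the axial C4 methyl and the lactone ring) to give the equatorial (5R) alcohol, while the lactone is inert to NaBH4 at this temperature.

**Step 4**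
Reactants: 5 (3aR,5R,7aS)-5-hydroxy-4,4,7a-trimethylhexahydro-1-benzofuran-2(3H)-one
Product: 6 (3aR,5S,7aS)-5-bromo-4,4,7a-trimethylhexahydro-1-benzofuran-2(3H)-one
Conditions: CBr4, P(n-C8H17)3, toluene, 70 °C
Reagents that add atoms: carbon tetrabromide, BrC(Br)(Br)Br
Why: Appel reaction with a trialkylphosphine: bromide displaces the alkoxyphosphonium group from the rear (SN2), inverting C5 from R (OH) to S (Br, syn to 3a-H and 7a-CH3); the more nucleophilic phosphine and the non-polar medium are chosen to disfavour ionisation at this neopentylic carbon, a transformation with precedent on 2,2-dimethylcyclohexanols.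

**Step 5**
Reactants: 6 (3aR,5S,7aS)-5-bromo-4,4,7a-trimethylhexahydro-1-benzofuran-2(3H)-one
Product: 7 (3aR,5S,7aS)-5-bromo-4,4,7a-trimethyloctahydro-1-benzofuran-2-ol (both anomers)
Conditions: i-Bu2AlH (1.1 equiv), CH2Cl2, −78 °C; aq. potassium sodium tartrate
Reagents that add atoms: none
Why: Partial reduction of a lactone: one hydride adds and the tetrahedral aluminium lactolate is stable at −78 °C, so the lactol is released only on work-up and the alkyl bromide is untouched.

**Step 6**
Reactants: 7 (3aR,5S,7aS)-5-bromo-4,4,7a-trimethyloctahydro-1-benzofuran-2-ol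
Product: 9 (3aR,5S,7aS)-5-bromo-4,4,7a-trimethyl-3a,4,5,6,7,7a-hexahydro-1-benzofuran, via lactol methanesulfonate 8 (not isolated)
Conditions: MsCl, Et3N (excess), CH2Cl2, −20 → 40 °C
Reagents that add atoms: none
Why: Dehydration of a lactol through its anomeric sulfonate: mesylate 8 ionises to the oxocarbenium ion (or undergoes E2) and Et3N removes a C3 proton to give the enol ether, under conditions that stay basic and so spare the acid-sensitive product and the secondary bromide.

**Step 7**
Reactants: 9 (3aR,5S,7aS)-5-bromo-4,4,7a-trimethyl-3a,4,5,6,7,7a-hexahydro-1-benzofuran; 10 methyl propiolate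
Product: 12 methyl (5aR,7S,9aS)-7-bromo-6,6,9a-trimethyl-5a,6,7,8,9,9a-hexahydro-1-benzoxepine-3-carboxylate, via cyclobutene cycloadduct 11 (not isolated)
Conditions: EtAlCl2 (1.1 equiv, hexane solution), CH2Cl2, −78 °C → rt, then 40 °C; aq. NaHCO3
Reagents that add atoms: none
Why: EtAlCl2 binds the propiolate carbonyl, the enol-ether β-carbon C3 of 9 adds to the terminal alkyne carbon, and the aluminium allenolate collapses onto the oxocarbenium carbon C2 to give the 2-oxabicyclo[3.2.0]heptene 11 (stepwise polar (2+2) cycloaddition, the four-membered ring closing by 4-exo-trig attack of the allenolate carbon). In 11 the ring oxygen (donor) and the ester (acceptor) flank the old C2–C3 bond, which should break heterolytically to an oxocarbenium/dienolate pair that is the polar form of diene ester 12, so ring B arises by ring expansion and not by end-to-end cyclisation, and no symmetry-forbidden concerted opening is needed. The closest known reaction type is the Lewis-acid-promoted (2+2) cycloaddition of enol ethers or enamines with acetylenic esters followed by cyclobutene opening as a two-carbon ring expansion. No lasting stereocentre is created: the two cyclobutane centres vanish on opening, and C5a, C7 and C9a are spectators. The selectivity needed is regiochemical (ester on C3, not C4), and it is secured by the matched polarity of the enol ether (nucleophilic at C3) and the propiolate (electrophilic at its terminal carbon). EtAlCl2 is chosen because its ethyl group destroys adventitious protic acid that would hydrolyse or oligomerise the enol ether, and at low temperature it should leave the secondary bromide alone.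

**Step 8**
Reactants: 12 methyl (5aR,7S,9aS)-7-bromo-6,6,9a-trimethyl-5a,6,7,8,9,9a-hexahydro-1-benzoxepine-3-carboxylate
Product: 14 methyl (2R,5aR,7S,9aS)-7-bromo-2-{[dimethyl(propan-2-yloxy)silyl]methyl}-6,6,9a-trimethyl-2,5,5a,6,7,8,9,9a-octahydro-1-benzoxepine-3-carboxylate, via deconjugated ester 13 (not isolated)
Conditions: (i-PrO)Me2SiCH2MgCl (1.5 equiv, pre-formed THF solution), CuBr·SMe2 (10 mol%), THF, −78 → −40 °C; AcOH, −78 °C; then DBU (0.2 equiv), CH2Cl2, 0 °C
Reagents that add atoms: (isopropoxydimethylsilyl)methylmagnesium chloride, CC(C)O[Si](C)(C)C[Mg]Cl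
Why: Copper-catalysed conjugate addition of a Grignard reagent to a β-alkoxy acrylate: the silylmethyl group should add to C2 on the convex face anti to ring A (syn to 5a-H and 9a-CH3), setting C2 as R under substrate control; the magnesium dienolate is protonated at C3 to give 13, and DBU then moves the double bond into conjugation (C3=C4) so that C5 becomes the CH2 of the target.

**Step 9**
Reactants: 14 methyl (2R,5aR,7S,9aS)-7-bromo-2-{[dimethyl(propan-2-yloxy)silyl]methyl}-6,6,9a-trimethyl-2,5,5a,6,7,8,9,9a-octahydro-1-benzoxepine-3-carboxylate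
Product: 15 methyl (2R,5aR,7S,9aS)-7-bromo-2-(hydroxymethyl)-6,6,9a-trimethyl-2,5,5a,6,7,8,9,9a-octahydro-1-benzoxepine-3-carboxylate
Conditions: 30% H2O2, KF, KHCO3, THF/MeOH, 0 °C → rt
Reagents that add atoms: hydrogen peroxide, OO
Why: Tamao–Fleming oxidation: peroxide attack at fluoride-activated silicon is followed by 1,2-shift of the CH2 group from silicon to oxygen, which unmasks the primary alcohol without touching C2, the enoate or the bromide; buffered conditions and direct use of 15 in the next step limit lactonisation onto the C3 ester.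

**Step 10**
Reactants: 15 methyl (2R,5aR,7S,9aS)-7-bromo-2-(hydroxymethyl)-6,6,9a-trimethyl-2,5,5a,6,7,8,9,9a-octahydro-1-benzoxepine-3-carboxylate
Product: 16 methyl (2R,5aR,7S,9aS)-7-bromo-2-(bromomethyl)-6,6,9a-trimethyl-2,5,5a,6,7,8,9,9a-octahydro-1-benzoxepine-3-carboxylate
Conditions: CBr4, PPh3, CH2Cl2, 0 °C
Reagents that add atoms: carbon tetrabromide, BrC(Br)(Br)Br
Why: Appel reaction at an unhindered primary carbon, a fast SN2 displacement that leaves the ester, the ring ether and the secondary bromide unchanged.

**Step 11**
Reactants: 16 methyl (2R,5aR,7S,9aS)-7-bromo-2-(bromomethyl)-6,6,9a-trimethyl-2,5,5a,6,7,8,9,9a-octahydro-1-benzoxepine-3-carboxylate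
Product: 17 [(2R,5aR,7S,9aS)-7-bromo-2-(bromomethyl)-6,6,9a-trimethyl-2,5,5a,6,7,8,9,9a-octahydro-1-benzoxepin-3-yl]methanol
Conditions: i-Bu2AlH (2.5 equiv), CH2Cl2, −78 °C; aq. potassium sodium tartrate
Reagents that add atoms: none
Why: 1,2-Reduction of the conjugated ester by two hydrides gives the allylic alcohol; at −78 °C i-Bu2AlH does not reduce alkyl bromides or the trisubstituted alkene.

**Compound list**

1 | α-angelica lactone (5-methylfuran-2(3H)-one) | CC1=CCC(=O)O1 | starting material
2 | 4-methylpent-1-en-3-one (isopropyl vinyl ketone) | CC(C)C(=O)C=C | starting material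
3 | (5S)-5-methyl-5-(4-methyl-3-oxopentyl)furan-2(5H)-one | CC(C)C(=O)CC[C@]1(C)OC(=O)C=C1 | intermediate
4 | (3aR,7aS)-4,4,7a-trimethylhexahydro-1-benzofuran-2,5-dione (cis-fused keto lactone) | CC1(C)[C@H]2CC(=O)O[C@@]2(C)CCC1=O | intermediate
5 | (3aR,5R,7aS)-5-hydroxy-4,4,7a-trimethylhexahydro-1-benzofuran-2(3H)-one | CC1(C)[C@H]2CC(=O)O[C@@]2(C)CC[C@H]1O | intermediate
6 | (3aR,5S,7aS)-5-bromo-4,4,7a-trimethylhexahydro-1-benzofuran-2(3H)-one | CC1(C)[C@H]2CC(=O)O[C@@]2(C)CC[C@@H]1Br | intermediate
7 | (3aR,5S,7aS)-5-bromo-4,4,7a-trimethyloctahydro-1-benzofuran-2-ol (lactol, both anomers) | CC1(C)[C@H]2CC(O)O[C@@]2(C)CC[C@@H]1Br | intermediate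
8 | (3aR,5S,7aS)-5-bromo-4,4,7a-trimethyloctahydro-1-benzofuran-2-yl methanesulfonate (both anomers, not isolated) | CC1(C)[C@H]2CC(OS(C)(=O)=O)O[C@@]2(C)CC[C@@H]1Br | intermediate
9 | (3aR,5S,7aS)-5-bromo-4,4,7a-trimethyl-3a,4,5,6,7,7a-hexahydro-1-benzofuran (cis-fused enol ether) | CC1(C)[C@H]2C=CO[C@@]2(C)CC[C@@H]1Br | intermediate
10 | methyl propiolate (methyl prop-2-ynoate) | C#CC(=O)OC | starting material
11 | cyclobutene cycloadduct: methyl 2-oxabicyclo[3.2.0]hept-6-ene-7-carboxylate with the bromotrimethylcyclohexane ring fused across C3–C4, cyclobutene on the face of 3a-H and 7a-CH3 (not isolated) | CC1(C)[C@H]2[C@@H]3C=C(C(=O)OC)[C@@H]3O[C@@]2(C)CC[C@@H]1Br | intermediate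
12 | methyl (5aR,7S,9aS)-7-bromo-6,6,9a-trimethyl-5a,6,7,8,9,9a-hexahydro-1-benzoxepine-3-carboxylate | CC1(C)[C@H]2C=CC(C(=O)OC)=CO[C@@]2(C)CC[C@@H]1Br | intermediate
13 | methyl (2R,5aR,7S,9aS)-7-bromo-2-{[dimethyl(propan-2-yloxy)silyl]methyl}-6,6,9a-trimethyl-2,3,5a,6,7,8,9,9a-octahydro-1-benzoxepine-3-carboxylate (C3 epimers, not isolated) | CC1(C)[C@H]2C=CC(C(=O)OC)[C@H](C[Si](C)(C)OC(C)C)O[C@@]2(C)CC[C@@H]1Br | intermediate
14 | methyl (2R,5aR,7S,9aS)-7-bromo-2-{[dimethyl(propan-2-yloxy)silyl]methyl}-6,6,9a-trimethyl-2,5,5a,6,7,8,9,9a-octahydro-1-benzoxepine-3-carboxylate | CC1(C)[C@H]2CC=C(C(=O)OC)[C@H](C[Si](C)(C)OC(C)C)O[C@@]2(C)CC[C@@H]1Br | intermediate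
15 | methyl (2R,5aR,7S,9aS)-7-bromo-2-(hydroxymethyl)-6,6,9a-trimethyl-2,5,5a,6,7,8,9,9a-octahydro-1-benzoxepine-3-carboxylate | CC1(C)[C@H]2CC=C(C(=O)OC)[C@H](CO)O[C@@]2(C)CC[C@@H]1Br | intermediate
16 | methyl (2R,5aR,7S,9aS)-7-bromo-2-(bromomethyl)-6,6,9a-trimethyl-2,5,5a,6,7,8,9,9a-octahydro-1-benzoxepine-3-carboxylate | CC1(C)[C@H]2CC=C(C(=O)OC)[C@H](CBr)O[C@@]2(C)CC[C@@H]1Br | intermediate
17 | [(2R,5aR,7S,9aS)-7-bromo-2-(bromomethyl)-6,6,9a-trimethyl-2,5,5a,6,7,8,9,9a-octahydro-1-benzoxepin-3-yl]methanol | CC1(C)[C@H]2CC=C(CO)[C@H](CBr)O[C@@]2(C)CC[C@@H]1Br | target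

**Step count.** Total: 11 steps. Longest linear sequence: 11 steps (1 → 17).

**Steps most likely to fail**

Step 7. The enol ether may be consumed by acid-induced hydrolysis or oligomerisation before it meets the activated propiolate, or the cycloadduct may stall at the cyclobutene without opening. The fallback sets out from lactol 7 and returns at diene ester 12, building ring B from the other end. The lithium enolate of methyl 3,3-dimethoxypropanoate (LiN(i-Pr)2, THF, −78 → 0 °C, excess) adds to the open hydroxy-aldehyde form of 7 and gives the ring-opened aldol adduct F1 (new C3–C4 bond). Camphorsulfonic acid in toluene at 80 °C over 4 Å molecular sieves should then close the tertiary alcohol onto the acetal carbon to the seven-membered cyclic methoxy acetal F2 (new O1–C2 bond). Pushed by the ring oxygen, F2 loses methanol across C2–C3 and water across C4–C5 to give 12.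

Step 4. The alkoxyphosphonium ion may ionise at the neopentylic carbon, so that Wagner–Meerwein ring contraction or elimination takes over from SN2 displacement. The fallback sets out from alcohol 5 and returns at bromide 6, separating activation from displacement. Tf2O and pyridine in CH2Cl2 at −30 °C give the triflate F3, which is displaced cold (toluene, −20 °C → rt) by the unsolvated bromide of n-Bu4NBr with inversion.

Step 8. The magnesium dienolate may expel the ring oxygen from C2 (β-elimination that opens ring B), and attack may also occur in part on the concave face. The fallback sets out from diene ester 12 and returns at hydroxy ester 15, replacing the organometallic by a radical conjugate addition in a protic medium, where no long-lived metal enolate exists. Potassium trifluoro{[(4-methoxyphenyl)methoxy]methyl}borate with 9-mesityl-10-methylacridinium perchlorate (5 mol%) under blue light in acetone/MeOH adds the alkoxymethyl radical to C2 (Giese reaction). DBU equilibration as in step 8 then gives the PMB ether F4. DDQ in CH2Cl2/water removes the PMB group to give 15.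

**Further compounds**

F1 | step 7 | methyl 4-(3-bromo-6-hydroxy-2,2,6-trimethylcyclohexyl)-2-(dimethoxymethyl)-3-hydroxybutanoate (ring stereocentres as in 7; mixture at the two new chain centres) | CC1(C)[C@@H](CC(O)C(C(=O)OC)C(OC)OC)[C@@](C)(O)CC[C@@H]1Br
F2 | step 7 | methyl (5aR,7S,9aS)-7-bromo-4-hydroxy-2-methoxy-6,6,9a-trimethyldecahydro-1-benzoxepine-3-carboxylate (mixture at C2, C3, C4) | CC1(C)[C@H]2CC(O)C(C(=O)OC)C(OC)O[C@@]2(C)CC[C@@H]1Br
F3 | step 4 | (3aR,5R,7aS)-4,4,7a-trimethyl-2-oxooctahydro-1-benzofuran-5-yl trifluoromethanesulfonate | CC1(C)[C@H]2CC(=O)O[C@@]2(C)CC[C@H]1OS(=O)(=O)C(F)(F)F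
F4 | step 8 | methyl (2R,5aR,7S,9aS)-7-bromo-2-{[(4-methoxyphenyl)methoxy]methyl}-6,6,9a-trimethyl-2,5,5a,6,7,8,9,9a-octahydro-1-benzoxepine-3-carboxylate | CC1(C)[C@H]2CC=C(C(=O)OC)[C@H](COCc3ccc(OC)cc3)O[C@@]2(C)CC[C@@H]1Br
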